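The central ring B of perrottetin F carries nothing except the diaryl ether oxygen at C1 and, para to it at C4, the CH2CH2 bridge to ring A. The route exploits this by not coupling two arenes through oxygen: ring B is instead built onto the O–C1 bond. A 2-aryloxybuta-1,3-diene made from the ring C phenol (ring D arm in place) supplies C1, C2, C5 and C6; a terminal ynone bearing ring A supplies C3, C4 and the bridge carbon as its carbonyl. One thermal Diels–Alder reaction forms C2–C3 and C4–C5, closes ring B as a 1,4-cyclohexadiene and unites both halves; aromatisation, deoxygenation and demethylation then finish the synthesis.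

Key step: step 7

Remark: ring A is the 3-oxygenated phenyl on the bridge to ring B, ring B the para-phenylene (C1 bears the ether oxygen, C4 the bridge), ring C the trioxygenated ring and ring D its 3-oxygenated phenethyl arm; the target has no stereocentre, and the E/Z mixture of 4 is taken on unseparated because step 2 removes the double bond.

Step 1
Reactants: 1 3-hydroxy-4,5-dimethoxybenzaldehyde; 2 (3-methoxybenzyl)triphenylphosphonium chloride
Product: 4 2,3-dimethoxy-5-[2-(3-methoxyphenyl)ethenyl]phenol (E/Z mixture), via benzylidenephosphorane ylide 3 (not isolated)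
Conditions: 2 (1.3 equiv), KOtBu (2.6 equiv), THF, 0 °C; then 1, 0 → 60 °C; aq NH4Cl
Reagents that add atoms: none
Why: Wittig olefination with a semi-stabilised benzylic ylide, in which the second equivalent of base holds the phenol as its potassium phenoxide, which sits meta to the formyl group and therefore does not deactivate the aldehyde by resonance.

Step 2
Reactants: 4 2,3-dimethoxy-5-[2-(3-methoxyphenyl)ethenyl]phenol (E/Z mixture)
Product: 5 2,3-dimethoxy-5-[2-(3-methoxyphenyl)ethyl]phenol
Conditions: H2 (1 atm), Pd/C (10 wt% Pd), EtOAc–MeOH, rt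
Reagents that add atoms: none
Why: Heterogeneous catalytic hydrogenation saturates the stilbene double bond of both geometric isomers to the same bibenzyl, while the phenol, the aryl methyl ethers and the arenes are inert under these mild conditions.

Step 3
Reactants: 5 2,3-dimethoxy-5-[2-(3-methoxyphenyl)ethyl]phenol; 6 acryloyl chloride
Product: 7 2,3-dimethoxy-5-[2-(3-methoxyphenyl)ethyl]phenyl prop-2-enoate
Conditions: 6 (1.2 equiv), Et3N (1.5 equiv), BHT (trace), CH2Cl2, 0 °C
Reagents that add atoms: none
Why: O-acylation of a phenol with an acid chloride and an amine base (Einhorn-type esterification) is fast at 0 °C even next to an ortho methoxy group, and the inhibitor and low temperature keep the acrylate from polymerising.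

Step 4
Reactants: 7 2,3-dimethoxy-5-[2-(3-methoxyphenyl)ethyl]phenyl prop-2-enoate
Product: 8 1-(buta-1,3-dien-2-yloxy)-2,3-dimethoxy-5-[2-(3-methoxyphenyl)ethyl]benzene
Conditions: Cp2Ti(μ-CH2)(μ-Cl)AlMe2 (Tebbe reagent, 1.2 equiv, toluene solution), pyridine, THF, −40 → 0 °C; 15% aq NaOH quench; filtration through basic Al2O3; used at once
Reagents that add atoms: Tebbe reagent, written as the Cp2Ti=CH2·ClAlMe2 adduct, C=[Ti](C1C=CC=C1)C1C=CC=C1.C[Al](C)Cl (adds the CH2 group)
Why: Tebbe methylenation, in which the titanium methylidene adds to the electrophilic aryl ester carbonyl and the oxatitanacyclobutane collapses to the enol ether, is established for aryl esters and for α,β-unsaturated esters (which give 2-oxybuta-1,3-dienes), and the low temperature and basic work-up spare the polymerisable, acid-labile diene.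

Step 5
Reactants: 9 2-(3-methoxyphenyl)acetic acid
Product: 11 N-methoxy-2-(3-methoxyphenyl)-N-methylacetamide, via acyl imidazolide 10 (not isolated)
Conditions: CDI (1.1 equiv), CH2Cl2, rt, 1 h; then MeNH(OMe)·HCl (1.3 equiv), rt
Reagents that add atoms: N,O-dimethylhydroxylamine hydrochloride, CNOC.Cl; 1,1'-carbonyldiimidazole, O=C(n1ccnc1)n1ccnc1 (imidazolyl group of intermediate 10 only)
Why: Weinreb amide formation by CDI activation proceeds through the acyl imidazolide with loss of CO2, and the imidazole released in the first stage frees the hydroxylamine from its hydrochloride for the acyl transfer.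

Step 6
Reactants: 11 N-methoxy-2-(3-methoxyphenyl)-N-methylacetamide
Product: 12 1-(3-methoxyphenyl)but-3-yn-2-one
Conditions: HC≡CMgBr (0.5 M in THF, 2.0 equiv), THF, −10 → 0 °C; inverse quench into cold 1 M aq NaHSO4; used at once
Reagents that add atoms: ethynylmagnesium bromide, C#C[Mg]Br
Why: Weinreb ketone synthesis, in which the magnesium-chelated tetrahedral adduct survives until work-up so that only one ethynyl group is added, and the inverse acidic quench protonates the released N,O-dimethylhydroxylamine before it can add to the ynone in a conjugate sense.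

Step 7
Reactants: 8 1-(buta-1,3-dien-2-yloxy)-2,3-dimethoxy-5-[2-(3-methoxyphenyl)ethyl]benzene; 12 1-(3-methoxyphenyl)but-3-yn-2-one
Product: 13 1-(4-{2,3-dimethoxy-5-[2-(3-methoxyphenyl)ethyl]phenoxy}cyclohexa-1,4-dien-1-yl)-2-(3-methoxyphenyl)ethan-1-one
Conditions: 12 (1.5 equiv), BHT (5 mol%), toluene (0.5 M), 90 °C, sealed base-washed tube, Ar; filtration through basic Al2O3; carried on directly
Reagents that add atoms: none
Why: A concerted, asynchronous, normal-electron-demand [4+2] cycloaddition: the HOMO of diene 8 has its largest coefficient on the CH2 terminus attached to the oxygen-bearing carbon (future C2) and the LUMO of ynone 12 on its terminal alkyne carbon (future C3), so C2–C3 bonding leads and C4–C5 follows in the same transition state. The closest known reaction type is the Diels–Alder reaction of 2-alkoxy- and 2-silyloxybuta-1,3-dienes with acetylenic ketones, which gives 1-oxy-4-acylcyclohexa-1,4-dienes. Ring B is closed by intermolecular cycloaddition, four carbons of the diene and two of the alkyne joining suprafacially into the six-membered carbocycle. No stereocentre is formed, since every ring carbon of 13 is sp2 or CH2. The step needs regioselectivity (oxygen para to the acyl group), secured by the oxygen donor on C1 of the diene and the acyl acceptor on the alkyne, which polarise the two partners in matching sense; it also needs the aryl enol ether to survive, which neutral, acid-free thermal conditions with a radical inhibitor secure.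

Step 8
Reactants: 13 1-(4-{2,3-dimethoxy-5-[2-(3-methoxyphenyl)ethyl]phenoxy}cyclohexa-1,4-dien-1-yl)-2-(3-methoxyphenyl)ethan-1-one
Product: 14 1-(4-{2,3-dimethoxy-5-[2-(3-methoxyphenyl)ethyl]phenoxy}phenyl)-2-(3-methoxyphenyl)ethan-1-one
Conditions: DDQ (1.05 equiv), NaHCO3 (solid), toluene, 0 °C → rt
Reagents that add atoms: none
Why: DDQ dehydrogenation of a 1,4-cyclohexadiene (hydride abstraction from a doubly allylic CH2, then proton loss) is driven by aromatisation and is fast enough at 0 °C to outrun oxidation of the bibenzylic positions, while the solid bicarbonate keeps the acidic hydroquinone from hydrolysing the enol ether before it has become a stable diaryl ether.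

Step 9
Reactants: 14 1-(4-{2,3-dimethoxy-5-[2-(3-methoxyphenyl)ethyl]phenoxy}phenyl)-2-(3-methoxyphenyl)ethan-1-one
Product: 15 1,2-dimethoxy-5-[2-(3-methoxyphenyl)ethyl]-3-{4-[2-(3-methoxyphenyl)ethyl]phenoxy}benzene (perrottetin F tetramethyl ether)
Conditions: Et3SiH (4 equiv), CF3CO2H–CH2Cl2 (1:1), 0 °C → rt
Reagents that add atoms: none
Why: Ionic hydrogenation (Kursanov–Parnes reduction) takes the aryl ketone through the benzylic alcohol to a benzylic cation stabilised by the para aryloxy group of ring B, which accepts a second hydride from the silane, while the diaryl ether and the methyl ethers are stable to the acid.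

Step 10
Reactants: 15 1,2-dimethoxy-5-[2-(3-methoxyphenyl)ethyl]-3-{4-[2-(3-methoxyphenyl)ethyl]phenoxy}benzene
Product: 16 perrottetin F, 5-[2-(3-hydroxyphenyl)ethyl]-3-{4-[2-(3-hydroxyphenyl)ethyl]phenoxy}benzene-1,2-diol
Conditions: BBr3 (1 M in CH2Cl2, 8 equiv), CH2Cl2, −78 °C → rt; then ice/H2O
Reagents that add atoms: none
Why: Lewis acid cleavage of aryl methyl ethers with BBr3 (ether–borane complex, bromide attack on the methyl group) should remove all four methyl groups, the diaryl ether being inert because neither of its carbons can be attacked by bromide, and hydrolysis of the aryl borates on work-up frees the four phenols.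

Compound list
1 | 3-hydroxy-4,5-dimethoxybenzaldehyde | COc1cc(C=O)cc(O)c1OC | starting material
2 | (3-methoxybenzyl)triphenylphosphonium chloride | COc1cccc(C[P+](c2ccccc2)(c2ccccc2)c2ccccc2)c1.[Cl-] | starting material
3 | (3-methoxybenzylidene)triphenylphosphorane | COc1cccc(C=P(c2ccccc2)(c2ccccc2)c2ccccc2)c1 | intermediate (not isolated)
4 | 2,3-dimethoxy-5-[2-(3-methoxyphenyl)ethenyl]phenol, E/Z mixture (geometry left open on purpose) | COc1cccc(C=Cc2cc(O)c(OC)c(OC)c2)c1 | intermediate
5 | 2,3-dimethoxy-5-[2-(3-methoxyphenyl)ethyl]phenol | COc1cccc(CCc2cc(O)c(OC)c(OC)c2)c1 | intermediate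
6 | acryloyl chloride | C=CC(=O)Cl | starting material
7 | 2,3-dimethoxy-5-[2-(3-methoxyphenyl)ethyl]phenyl prop-2-enoate | C=CC(=O)Oc1cc(CCc2cccc(OC)c2)cc(OC)c1OC | intermediate
8 | 1-(buta-1,3-dien-2-yloxy)-2,3-dimethoxy-5-[2-(3-methoxyphenyl)ethyl]benzene | C=CC(=C)Oc1cc(CCc2cccc(OC)c2)cc(OC)c1OC | intermediate
9 | 2-(3-methoxyphenyl)acetic acid | COc1cccc(CC(=O)O)c1 | starting material
10 | 1-(1H-imidazol-1-yl)-2-(3-methoxyphenyl)ethan-1-one (acyl imidazolide) | COc1cccc(CC(=O)n2ccnc2)c1 | intermediate (not isolated)
11 | N-methoxy-2-(3-methoxyphenyl)-N-methylacetamide | COc1cccc(CC(=O)N(C)OC)c1 | intermediate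
12 | 1-(3-methoxyphenyl)but-3-yn-2-one | C#CC(=O)Cc1cccc(OC)c1 | intermediate
13 | 1-(4-{2,3-dimethoxy-5-[2-(3-methoxyphenyl)ethyl]phenoxy}cyclohexa-1,4-dien-1-yl)-2-(3-methoxyphenyl)ethan-1-one | COc1cccc(CC(=O)C2=CCC(Oc3cc(CCc4cccc(OC)c4)cc(OC)c3OC)=CC2)c1 | intermediate
14 | 1-(4-{2,3-dimethoxy-5-[2-(3-methoxyphenyl)ethyl]phenoxy}phenyl)-2-(3-methoxyphenyl)ethan-1-one | COc1cccc(CC(=O)c2ccc(Oc3cc(CCc4cccc(OC)c4)cc(OC)c3OC)cc2)c1 | intermediate
15 | 1,2-dimethoxy-5-[2-(3-methoxyphenyl)ethyl]-3-{4-[2-(3-methoxyphenyl)ethyl]phenoxy}benzene | COc1cccc(CCc2ccc(Oc3cc(CCc4cccc(OC)c4)cc(OC)c3OC)cc2)c1 | intermediate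
16 | perrottetin F | Oc1cccc(CCc2ccc(Oc3cc(CCc4cccc(O)c4)cc(O)c3O)cc2)c1 | target

Total step count: 10. Longest linear sequence: 8 steps (steps 1, 2, 3, 4, 7, 8, 9, 10 from aldehyde 1); the ynone branch (steps 5 and 6) joins at step 7.

Steps most likely to fail

Most at risk is step 7. The cycloaddition may be outrun by polymerisation of the 2-aryloxydiene or by thermal self-condensation of the enolisable ynone, or the two regiochemical orientations may not be separated well enough. The fallback buys ring B instead of building it and uses known chemistry only. Setting out from phenol 5, nucleophilic aromatic substitution on 4-fluorobenzaldehyde (K2CO3, DMF, 130 °C) should give 4-{2,3-dimethoxy-5-[2-(3-methoxyphenyl)ethyl]phenoxy}benzaldehyde F1. Wittig olefination with the ylide from salt 2 (KOtBu, THF) should then give 1,2-dimethoxy-5-[2-(3-methoxyphenyl)ethyl]-3-{4-[2-(3-methoxyphenyl)ethenyl]phenoxy}benzene F2 as an E/Z mixture. Hydrogenation (H2, Pd/C, EtOAc) brings the fallback back to the route at tetramethyl ether 15.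

Second is step 4. The acrylate or the product diene may polymerise, the titanium methylidene may engage the vinyl group instead of the carbonyl, or the enol ether may be hydrolysed back to the phenol during work-up. The fallback avoids carbonyl methylenation altogether and again sets out from phenol 5. Tsuji–Trost-type opening of 2-vinyloxirane at its internal allylic carbon (Pd2(dba)3·CHCl3 as zerovalent palladium source, racemic trans-1,2-diaminocyclohexane bis(2-diphenylphosphinobenzamide) ligand, CH2Cl2, rt) should give racemic 2-{2,3-dimethoxy-5-[2-(3-methoxyphenyl)ethyl]phenoxy}but-3-en-1-ol F3. Mesylation (MsCl, Et3N, CH2Cl2, 0 °C) gives 2-{2,3-dimethoxy-5-[2-(3-methoxyphenyl)ethyl]phenoxy}but-3-en-1-yl methanesulfonate F4. E2 elimination with KOtBu (THF, 0 °C) removes the hydrogen on the oxygen-bearing allylic carbon, erases the stereocentre and comes back to the route at diene 8.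

Third is step 6. The liberated N,O-dimethylhydroxylamine may add to the terminal ynone during the quench, or the Grignard reagent may deprotonate the benzylic CH2 of the amide and stall conversion. The fallback sets out from Weinreb amide 11 and forms the ynone by oxidation, with no amine present at that stage. Reduction with i-Bu2AlH (THF, −78 °C) gives (3-methoxyphenyl)acetaldehyde F5, and addition of ethynylmagnesium bromide (THF, −78 → 0 °C) gives racemic 1-(3-methoxyphenyl)but-3-yn-2-ol F6. Oxidation with Dess–Martin periodinane (NaHCO3, CH2Cl2, 0 °C) comes back to the route at ynone 12.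

Further compounds
F1 | step 7 | 4-{2,3-dimethoxy-5-[2-(3-methoxyphenyl)ethyl]phenoxy}benzaldehyde | O=Cc1ccc(Oc2cc(CCc3cccc(OC)c3)cc(OC)c2OC)cc1
F2 | step 7 | 1,2-dimethoxy-5-[2-(3-methoxyphenyl)ethyl]-3-{4-[2-(3-methoxyphenyl)ethenyl]phenoxy}benzene (E/Z mixture) | COc1cccc(C=Cc2ccc(Oc3cc(CCc4cccc(OC)c4)cc(OC)c3OC)cc2)c1
F3 | step 4 | 2-{2,3-dimethoxy-5-[2-(3-methoxyphenyl)ethyl]phenoxy}but-3-en-1-ol (racemic) | C=CC(CO)Oc1cc(CCc2cccc(OC)c2)cc(OC)c1OC
F4 | step 4 | 2-{2,3-dimethoxy-5-[2-(3-methoxyphenyl)ethyl]phenoxy}but-3-en-1-yl methanesulfonate (racemic) | C=CC(COS(C)(=O)=O)Oc1cc(CCc2cccc(OC)c2)cc(OC)c1OC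
F5 | step 6 | (3-methoxyphenyl)acetaldehyde | COc1cccc(CC=O)c1
F6 | step 6 | 1-(3-methoxyphenyl)but-3-yn-2-ol (racemic) | COc1cccc(CC(O)C#C)c1
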